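**Plan**
- Retrosynthesis cuts first the ArCH2–CH= bond of the geranyl chain (C1'–C2'), then the O1–C2 bond of the pyranone ring, then the C4–C4a aryl–acyl bond.
- Enabling feature: the chain carbon sits on C6 of the benzo ring between the C5 and C7 hydroxyls, so a leaving group on that CH2 departs to an o-quinone methide; the same phenol oxygen binds boron and passes an (E)-alkenyl group to the exocyclic carbon.
- Regiochemistry: O1 is para to C6, so the arene precursor (4-OBn, 2,6-bis-OMOM benzyl silyl ether) has a mirror plane and its two ring C–H bonds are equivalent; ortho-lithiation/acylation cannot give a regioisomer.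
- Forward order: arene → aryl ketone (C4–C4a) → pyranone ring by intramolecular Mitsunobu (O1–C2) → acid methanolysis to the 6-CH2OMe-5,7-diol → chain joined last on the unprotected flavanone.
- Stereochemistry: C2 (S) comes from ethyl (R)-3-hydroxy-3-phenylpropanoate by SN2 inversion in the Mitsunobu closure; the E alkene comes from syn-carboalumination of 6-methylhept-5-en-1-yne and is carried through I → Li → B with retention.

Key step: step 13

Remark: the target is read as (2S)-6-geranyl-5,7-dihydroxyflavanone with an E 2',3'-alkene; compounds 1, 6 and 15 are taken as purchasable.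

**Step 1**
Reactants: 1 methyl 2,4,6-trihydroxybenzoate
Product: 2 methyl 4-(benzyloxy)-2,6-dihydroxybenzoate
Conditions: BnBr (1.0 equiv), K2CO3 (1.1 equiv), acetone, rt
Reagents that add atoms: benzyl bromide, BrCc1ccccc1
Why: Williamson etherification: the 2- and 6-hydroxyls are hydrogen-bonded to the ester, so with one equivalent of base only the para hydroxyl (most acidic, least hindered) should be benzylated, which marks the oxygen that later becomes O1.

**Step 2**
Reactants: 2 methyl 4-(benzyloxy)-2,6-dihydroxybenzoate
Product: 3 methyl 4-(benzyloxy)-2,6-bis(methoxymethoxy)benzoate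
Conditions: NaH (2.4 equiv), MOMCl (2.4 equiv), DMF, 0 °C to rt
Reagents that add atoms: chloromethyl methyl ether, COCCl
Why: O-alkylation of the two sodium phenoxides (acetal protection) should go to completion once NaH has broken the hydrogen bonds, and it supplies the directing groups for the later ortho-lithiation.

**Step 3**
Reactants: 3 methyl 4-(benzyloxy)-2,6-bis(methoxymethoxy)benzoate
Product: 4 [4-(benzyloxy)-2,6-bis(methoxymethoxy)phenyl]methanol
Conditions: LiAlH4, THF, 0 °C to rt; H2O/aq NaOH work-up
Reagents that add atoms: none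
Why: Hydride reduction of the hindered aryl ester to the primary benzylic alcohol leaves the benzyl ether and MOM acetals untouched, and the basic work-up avoids ionising the electron-rich benzylic alcohol.

**Step 4**
Reactants: 4 [4-(benzyloxy)-2,6-bis(methoxymethoxy)phenyl]methanol
Product: 5 {[4-(benzyloxy)-2,6-bis(methoxymethoxy)phenyl]methoxy}(tert-butyl)dimethylsilane
Conditions: TBSCl, imidazole, DMF, rt
Reagents that add atoms: tert-butyldimethylsilyl chloride, CC(C)(C)[Si](C)(C)Cl
Why: Standard silylation of the primary alcohol masks the benzylic oxygen as a group that should survive organolithium, hydrogenolysis and Mitsunobu conditions and is removed later by acid.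

**Step 5**
Reactants: 6 ethyl (R)-3-hydroxy-3-phenylpropanoate
Product: 7 (R)-3-hydroxy-N-methoxy-N-methyl-3-phenylpropanamide
Conditions: MeNH(OMe)·HCl (1.5 equiv), i-PrMgCl (4 equiv), THF, −20 to 0 °C
Reagents that add atoms: N,O-dimethylhydroxylamine hydrochloride, CNOC.Cl
Why: Aminolysis of the ester by the chloromagnesium amide (Weinreb amide formation) at low temperature does not touch the carbinol carbon, so the R configuration of the purchased ester is retained.

**Step 6**
Reactants: 5 {[4-(benzyloxy)-2,6-bis(methoxymethoxy)phenyl]methoxy}(tert-butyl)dimethylsilane; 7 (R)-3-hydroxy-N-methoxy-N-methyl-3-phenylpropanamide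
Product: 10 (R)-1-[6-(benzyloxy)-3-{[(tert-butyldimethylsilyl)oxy]methyl}-2,4-bis(methoxymethoxy)phenyl]-3-hydroxy-3-phenylpropan-1-one, via aryllithium 8 (not isolated), via chloromagnesium alkoxide 9 (not isolated)
Conditions: 5, n-BuLi (1.1 equiv), THF, 0 °C; 7, i-PrMgCl (1.0 equiv), THF, −40 °C; combine at −78 °C, then 0 °C; aq NH4Cl
Reagents that add atoms: none
Why: Directed ortho-metalation: the two ring C–H bonds of 5 are equivalent by mirror symmetry and each lies between an OMOM and the benzyloxy group, so n-BuLi should give the single aryllithium 8, which acylates the Weinreb amide (stable tetrahedral chelate, no over-addition) while the hydroxyl is masked as alkoxide 9; the stereocentre is not involved.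

**Step 7**
Reactants: 10 (R)-1-[6-(benzyloxy)-3-{[(tert-butyldimethylsilyl)oxy]methyl}-2,4-bis(methoxymethoxy)phenyl]-3-hydroxy-3-phenylpropan-1-one
Product: 11 (R)-1-[3-{[(tert-butyldimethylsilyl)oxy]methyl}-6-hydroxy-2,4-bis(methoxymethoxy)phenyl]-3-hydroxy-3-phenylpropan-1-one
Conditions: H2 (1 atm), 10% Pd/C, EtOAc, rt
Reagents that add atoms: none
Why: Catalytic hydrogenolysis should cleave the aryl benzyl ether much faster than the hindered benzylic silyl ether or the secondary benzylic alcohol, unmasking the one phenol (ortho to the ketone) that is to become O1.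

**Step 8**
Reactants: 11 (R)-1-[3-{[(tert-butyldimethylsilyl)oxy]methyl}-6-hydroxy-2,4-bis(methoxymethoxy)phenyl]-3-hydroxy-3-phenylpropan-1-one
Product: 12 (S)-6-{[(tert-butyldimethylsilyl)oxy]methyl}-5,7-bis(methoxymethoxy)-2-phenylchroman-4-one
Conditions: PPh3, DIAD, THF, 0 °C
Reagents that add atoms: none
Why: Intramolecular Mitsunobu etherification (6-exo-tet SN2): the only free phenol displaces the phosphonium-activated benzylic oxygen with inversion, turning the R carbinol into S at C2 and placing the CH2OTBS carbon at C6 without ambiguity.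

**Step 9**
Reactants: 12 (S)-6-{[(tert-butyldimethylsilyl)oxy]methyl}-5,7-bis(methoxymethoxy)-2-phenylchroman-4-one
Product: 14 (S)-5,7-dihydroxy-6-(methoxymethyl)-2-phenylchroman-4-one, via 6-hydroxymethyl flavanone 13 (not isolated)
Conditions: HCl (1–2 M), MeOH, 40 °C, dilute
Reagents that add atoms: methanol, CO
Why: Acid methanolysis removes both MOM acetals and the TBS ether, and the resulting 2,6-dihydroxybenzylic alcohol 13 ionises readily and is captured by the solvent (SN1 solvolysis) to give the methyl ether, an exchange that is degenerate in methanol once 14 has formed; without base C2 should not epimerise.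

**Step 10**
Reactants: 15 6-methylhept-5-en-2-one
Product: 17 6-methylhept-5-en-1-yne, via enol phosphate 16 (not isolated)
Conditions: LDA (1.05 equiv), THF, −78 °C; ClP(O)(OEt)2; LDA (2.2 equiv), −78 °C to rt; aq work-up
Reagents that add atoms: none
Why: Kinetic deprotonation at the methyl group, O-phosphorylation to the terminal enol phosphate and LDA-induced elimination of diethyl phosphate is the standard methyl ketone to terminal alkyne conversion and leaves the trisubstituted alkene untouched.

**Step 11**
Reactants: 17 6-methylhept-5-en-1-yne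
Product: 19 (E)-1-iodo-2,6-dimethylhepta-1,5-diene, via alkenylalane 18 (not isolated)
Conditions: AlMe3 (2 equiv), Cp2ZrCl2 (20 mol%), CH2Cl2, 0 °C to rt; I2, THF, −30 °C
Reagents that add atoms: trimethylaluminium, C[Al](C)C; iodine, II
Why: Zirconium-catalysed carboalumination (Negishi) adds methyl and aluminium syn across the terminal alkyne with methyl on the internal carbon, and iodinolysis of the C–Al bond with retention should give the E iodide as a single isomer.

**Step 12**
Reactants: 19 (E)-1-iodo-2,6-dimethylhepta-1,5-diene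
Product: 22 [(E)-2,6-dimethylhepta-1,5-dien-1-yl]boronic acid, via alkenyllithium 20 (not isolated), via lithium borate 21 (not isolated)
Conditions: t-BuLi (2.0 equiv), Et2O, −78 °C; B(Oi-Pr)3, −78 °C to rt; 1 M aq HCl
Reagents that add atoms: triisopropyl borate, CC(C)OB(OC(C)C)OC(C)C; water, O
Why: Iodine–lithium exchange and trapping of the alkenyllithium with the borate both proceed with retention at the sp2 carbon, so acidic hydrolysis of borate 21 should give the E boronic acid.

**Step 13**
Reactants: 14 (S)-5,7-dihydroxy-6-(methoxymethyl)-2-phenylchroman-4-one; 22 [(E)-2,6-dimethylhepta-1,5-dien-1-yl]boronic acid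
Product: 24 (S)-6-[(2E)-3,7-dimethylocta-2,6-dien-1-yl]-5,7-dihydroxy-2-phenylchroman-4-one, via o-quinone methide 23 (not isolated)
Conditions: 22 (2.0 equiv), 2,2'-biphenol (20 mol%), 4 Å MS, PhMe, 60 °C; aq work-up
Reagents that add atoms: none
Why: Boron–oxygen exchange ties the boronic acid to a phenolic oxygen flanking C6, and this Lewis-acidic boron assists loss of methanol from the C6 benzylic carbon to give o-quinone methide 23 (through O7 or O5, both leading to the same product), whose carbonyl oxygen holds a tetracoordinate alkenylboronate that shifts its alkenyl group to the exocyclic methylene through a six-membered transition state, rearomatising the ring. The closest known reaction type is the biphenol-catalysed conjugate addition of alkenylboronates to o-quinone methides generated in situ from o-hydroxybenzyl ethers, a Petasis-type boron-to-carbon transfer. No ring is closed and no stereocentre is created; the alkenyl group migrates with retention, so the E geometry of 22 is carried into the chain. The step needs C–C bond formation only at the exocyclic carbon on C6, which is secured because C8 carries no leaving group and the alkenyl group is delivered intramolecularly from the neighbouring oxygen, which should outrun capture of 23 by a second flavanone or by the trisubstituted alkene; the excess of 22 supports this. The medium contains no base, so the C2 stereocentre (which opens to the chalcone only under base) and the free phenols need no protection.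

**Compound list**
1 | methyl 2,4,6-trihydroxybenzoate | COC(=O)c1c(O)cc(O)cc1O | starting material
2 | methyl 4-(benzyloxy)-2,6-dihydroxybenzoate | COC(=O)c1c(O)cc(OCc2ccccc2)cc1O | intermediate
3 | methyl 4-(benzyloxy)-2,6-bis(methoxymethoxy)benzoate | COC(=O)c1c(OCOC)cc(OCc2ccccc2)cc1OCOC | intermediate
4 | [4-(benzyloxy)-2,6-bis(methoxymethoxy)phenyl]methanol | OCc1c(OCOC)cc(OCc2ccccc2)cc1OCOC | intermediate
5 | {[4-(benzyloxy)-2,6-bis(methoxymethoxy)phenyl]methoxy}(tert-butyl)dimethylsilane | CC(C)(C)[Si](C)(C)OCc1c(OCOC)cc(OCc2ccccc2)cc1OCOC | intermediate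
6 | ethyl (R)-3-hydroxy-3-phenylpropanoate | CCOC(=O)C[C@@H](O)c1ccccc1 | starting material
7 | (R)-3-hydroxy-N-methoxy-N-methyl-3-phenylpropanamide | CON(C)C(=O)C[C@@H](O)c1ccccc1 | intermediate
8 | [6-(benzyloxy)-3-{[(tert-butyldimethylsilyl)oxy]methyl}-2,4-bis(methoxymethoxy)phenyl]lithium (formed in situ) | [Li]c1c(OCc2ccccc2)cc(OCOC)c(CO[Si](C)(C)C(C)(C)C)c1OCOC | intermediate
9 | chloromagnesium (R)-alkoxide of 7 (formed in situ) | CON(C)C(=O)C[C@@H](O[Mg]Cl)c1ccccc1 | intermediate
10 | (R)-1-[6-(benzyloxy)-3-{[(tert-butyldimethylsilyl)oxy]methyl}-2,4-bis(methoxymethoxy)phenyl]-3-hydroxy-3-phenylpropan-1-one | O=C(C[C@@H](O)c1ccccc1)c1c(OCc2ccccc2)cc(OCOC)c(CO[Si](C)(C)C(C)(C)C)c1OCOC | intermediate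
11 | (R)-1-[3-{[(tert-butyldimethylsilyl)oxy]methyl}-6-hydroxy-2,4-bis(methoxymethoxy)phenyl]-3-hydroxy-3-phenylpropan-1-one | O=C(C[C@@H](O)c1ccccc1)c1c(O)cc(OCOC)c(CO[Si](C)(C)C(C)(C)C)c1OCOC | intermediate
12 | (S)-6-{[(tert-butyldimethylsilyl)oxy]methyl}-5,7-bis(methoxymethoxy)-2-phenylchroman-4-one | O=C1C[C@@H](c2ccccc2)Oc2cc(OCOC)c(CO[Si](C)(C)C(C)(C)C)c(OCOC)c21 | intermediate
13 | (S)-5,7-dihydroxy-6-(hydroxymethyl)-2-phenylchroman-4-one (formed in situ) | O=C1C[C@@H](c2ccccc2)Oc2cc(O)c(CO)c(O)c21 | intermediate
14 | (S)-5,7-dihydroxy-6-(methoxymethyl)-2-phenylchroman-4-one | O=C1C[C@@H](c2ccccc2)Oc2cc(O)c(COC)c(O)c21 | intermediate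
15 | 6-methylhept-5-en-2-one | CC(=O)CCC=C(C)C | starting material
16 | diethyl 6-methylhepta-1,5-dien-2-yl phosphate (formed in situ) | C=C(CCC=C(C)C)OP(=O)(OCC)OCC | intermediate
17 | 6-methylhept-5-en-1-yne | C#CCCC=C(C)C | intermediate
18 | [(E)-2,6-dimethylhepta-1,5-dien-1-yl]dimethylalane (formed in situ) | C[Al](C)/C=C(\C)CCC=C(C)C | intermediate
19 | (E)-1-iodo-2,6-dimethylhepta-1,5-diene | I/C=C(\C)CCC=C(C)C | intermediate
20 | [(E)-2,6-dimethylhepta-1,5-dien-1-yl]lithium (formed in situ) | [Li]/C=C(\C)CCC=C(C)C | intermediate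
21 | lithium [(E)-2,6-dimethylhepta-1,5-dien-1-yl]tri(propan-2-yloxy)borate (formed in situ) | [Li+].CC(C)O[B-](OC(C)C)(OC(C)C)/C=C(\C)CCC=C(C)C | intermediate
22 | [(E)-2,6-dimethylhepta-1,5-dien-1-yl]boronic acid | OB(O)/C=C(\C)CCC=C(C)C | intermediate
23 | (S)-5-hydroxy-6-methylidene-2-phenyl-2,3-dihydro-4H-chromene-4,7(6H)-dione, the o-quinone methide (formed in situ) | O=C1C[C@@H](c2ccccc2)OC2=CC(=O)C(=C)C(O)=C12 | intermediate
24 | (S)-6-[(2E)-3,7-dimethylocta-2,6-dien-1-yl]-5,7-dihydroxy-2-phenylchroman-4-one | CC(C)=CCC/C(C)=C/Cc1c(O)cc2c(c1O)C(=O)C[C@@H](c1ccccc1)O2 | target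

**Step count and risks**
Total steps: 13. Longest linear sequence: 9 (steps 1, 2, 3, 4, 6, 7, 8, 9, 13).

Steps most likely to fail:

1. Step 13. The o-quinone methide may be consumed before alkenyl transfer: by attack of C8 of a second flavanone (methylene-bridged dimers), by [4+2] addition of the trisubstituted alkene, or the boronic acid may protodeboronate. The fallback sets out from 12 and returns at 24, replacing the o-quinone methide event by a nickel-catalysed cross-coupling on the protected flavanone. Compound 12 would be desilylated (TBAF buffered with AcOH, THF) to (S)-6-(hydroxymethyl)-5,7-bis(methoxymethoxy)-2-phenylchroman-4-one F1. F1 would be converted (MsCl, Et3N, LiCl, THF, 0 °C) into (S)-6-(chloromethyl)-5,7-bis(methoxymethoxy)-2-phenylchroman-4-one F2, used crude. F2 would be coupled with alkenylalane 18 (made as in step 11, excess AlMe3 removed in vacuo) under Ni(0) catalysis (NiCl2(PPh3)2 reduced with n-BuLi, THF, rt) to (S)-6-[(2E)-3,7-dimethylocta-2,6-dien-1-yl]-5,7-bis(methoxymethoxy)-2-phenylchroman-4-one F3. Brief HCl/MeOH would then remove the MOM groups to give 24.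

2. Step 8. The activated benzylic alcohol may eliminate (E1cB) to the chalcone, or ionise at the benzylic carbon and erode the enantiomeric purity. The fallback sets out from 11 and returns at 12, giving up stereospecific displacement for cyclisation followed by resolution. KOH in EtOH should dehydrate 11 to (E)-1-[3-{[(tert-butyldimethylsilyl)oxy]methyl}-6-hydroxy-2,4-bis(methoxymethoxy)phenyl]-3-phenylprop-2-en-1-one F4. NaOAc in refluxing EtOH should close F4 by oxa-Michael addition to racemic 6-{[(tert-butyldimethylsilyl)oxy]methyl}-5,7-bis(methoxymethoxy)-2-phenylchroman-4-one F5. Preparative chromatography on a chiral stationary phase would deliver the S enantiomer 12.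

3. Step 6. Deprotonation may compete at the benzylic positions (OCH2Ph, ArCH2OSi) or ring lithiation may stay incomplete, so the aryllithium is not formed cleanly. The fallback sets out from 5 and returns at 8 (and so at 10), fixing the metalation site by halogenation instead of by C–H acidity. NBS (MeCN, 0 °C) should brominate one of the two equivalent ring positions to give 1-(benzyloxy)-2-bromo-4-{[(tert-butyldimethylsilyl)oxy]methyl}-3,5-bis(methoxymethoxy)benzene F6. Bromine–lithium exchange (t-BuLi, THF, −78 °C) would generate 8 at low temperature, to be trapped at once with alkoxide 9 as in step 6.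

**Further compounds**
F1 | step 13 | (S)-6-(hydroxymethyl)-5,7-bis(methoxymethoxy)-2-phenylchroman-4-one | O=C1C[C@@H](c2ccccc2)Oc2cc(OCOC)c(CO)c(OCOC)c21
F2 | step 13 | (S)-6-(chloromethyl)-5,7-bis(methoxymethoxy)-2-phenylchroman-4-one | O=C1C[C@@H](c2ccccc2)Oc2cc(OCOC)c(CCl)c(OCOC)c21
F3 | step 13 | (S)-6-[(2E)-3,7-dimethylocta-2,6-dien-1-yl]-5,7-bis(methoxymethoxy)-2-phenylchroman-4-one | CC(C)=CCC/C(C)=C/Cc1c(OCOC)cc2c(c1OCOC)C(=O)C[C@@H](c1ccccc1)O2
F4 | step 8 | (E)-1-[3-{[(tert-butyldimethylsilyl)oxy]methyl}-6-hydroxy-2,4-bis(methoxymethoxy)phenyl]-3-phenylprop-2-en-1-one | O=C(/C=C/c1ccccc1)c1c(O)cc(OCOC)c(CO[Si](C)(C)C(C)(C)C)c1OCOC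
F5 | step 8 | racemic 6-{[(tert-butyldimethylsilyl)oxy]methyl}-5,7-bis(methoxymethoxy)-2-phenylchroman-4-one | O=C1CC(c2ccccc2)Oc2cc(OCOC)c(CO[Si](C)(C)C(C)(C)C)c(OCOC)c21
F6 | step 6 | 1-(benzyloxy)-2-bromo-4-{[(tert-butyldimethylsilyl)oxy]methyl}-3,5-bis(methoxymethoxy)benzene | Brc1c(OCc2ccccc2)cc(OCOC)c(CO[Si](C)(C)C(C)(C)C)c1OCOC
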